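## Retrosynthetic overview

1. Structural feature: in ring C of the top unit and of the middle unit, O1 is bonded to C2 and the free hydroxyl sits on C3 (2,3-cis, 3,4-trans). This O1–C2/C3–OH pair is the 1,2-transposed form of a trans-3-aryl-2,3-dihydrobenzofuran whose ring oxygen is on the future C3 and whose exocyclic α-hydroxybenzyl carbon is the future C2.
2. Key disconnection: O1–C2 and C3–O of both upper rings C (four bonds, two rings, C2 and C3 of both units) are made in one operation from bis(furanyl carbinol) 25 through aryl-bridged oxonium ions. The two B rings involved carry pivalates instead of benzyl ethers, so that the benzylic sulfonates cannot simply ionise.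
3. Before that: two o-quinone methide [4+1] annulations with a cinchona alkaloid-bound aroylmethyl ammonium ylide (top furan first, then middle furan), then Felkin–Anh reduction of both aroyl ketones. Chelate control is not used, because it would give the C2-epimeric, 2,3-trans series.
4. Skeleton: C4(middle)–C6(lower) from the C6-lithiated epicatechin derivative 15 and aldehyde 8; C4(top)–C8(middle) from Br/Li exchange on the same ring and aldehyde 9. Two sulfones gate the quinone methides and are released one at a time by unmasking the flanking phenol (TBS, then allyl).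
5. Ring order: ring C of the lower unit (from (−)-epicatechin) → top furan → middle furan → rings C of the top and middle units together (step 18) → deacylation, MOM removal, hydrogenolysis.

Key step: step 18

Remarks on the chemistry:
- Atom numbers O1, C2, C3, C4, C4a, C5–C8, C8a are flavan numbers of the unit named; primed numbers (O1', C2', C3') are dihydrobenzofuran numbers.
- In 25 and 28 the catechols of the top and middle B rings are pivalates and the lower catechol is a diphenylmethylene ketal; these are spectator-group changes only.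
- The alkaloid in 14 (quinine or quinidine) is defined as the one whose ylide gives the (2'S)-trans furans drawn; a trial annulation shows which salt is to be used in steps 14 and 16.
- The carbinol and sulfone carbons of 16, 18, 19, 21 and 22 are epimer mixtures that converge at the quinone methide stage.

## Route

Step 1
Reactants: 1 (−)-epicatechin
Product: 2 3',4'-O-(diphenylmethylene)-(−)-epicatechin
Conditions: Ph2CCl2 (1.2 equiv), K2CO3, MeCN, rt
Reagents that add atoms: dichlorodiphenylmethane, ClC(Cl)(c1ccccc1)c1ccccc1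
Why: Ketal formation between the geminal dichloride and the only vicinal diphenol (double O-alkylation closing a 1,3-benzodioxole) should be selective because isolated phenols cannot give a stable product with this reagent, and no stereocenter is touched.

Step 2
Reactants: 2 3',4'-O-(diphenylmethylene)-(−)-epicatechin
Product: 3 5,7-bis-O-(methoxymethyl)-3',4'-O-(diphenylmethylene)-(−)-epicatechin
Conditions: MOMCl (2.4 equiv), K2CO3, acetone, 0 °C → rt
Reagents that add atoms: chloromethyl methyl ether, COCCl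
Why: Williamson etherification of the two phenoxides formed by carbonate, which does not deprotonate the secondary 3-hydroxyl; the two acetal ethers flanking C6 are the directing groups for step 11.

Step 3
Reactants: 3 5,7-bis-O-(methoxymethyl)-3',4'-O-(diphenylmethylene)-(−)-epicatechin
Product: 4 3-O-benzyl-5,7-bis-O-(methoxymethyl)-3',4'-O-(diphenylmethylene)-(−)-epicatechin (lower unit)
Conditions: NaH, BnBr, n-Bu4NI (cat.), DMF, 0 °C → rt
Reagents that add atoms: benzyl bromide, BrCc1ccccc1
Why: Williamson benzylation of the sodium alkoxide; with every phenol masked, base cannot open ring C through a quinone methide, so C2 and C3 keep the (2R,3R) configuration.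

Step 4
Reactants: 5 2,4,6-trihydroxybenzaldehyde
Product: 6 2,4-bis(benzyloxy)-6-hydroxybenzaldehyde
Conditions: BnBr (2.05 equiv), K2CO3, DMF, rt
Reagents that add atoms: benzyl bromide, BrCc1ccccc1
Why: Williamson etherification in which the para hydroxyl and one ortho hydroxyl react, while the remaining ortho hydroxyl is held in a hydrogen bond to the formyl group and should stay free.

Step 5
Reactants: 6 2,4-bis(benzyloxy)-6-hydroxybenzaldehyde
Product: 7 4,6-bis(benzyloxy)-3-bromo-2-hydroxybenzaldehyde
Conditions: NBS (1.0 equiv), CH2Cl2, 0 °C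
Reagents that add atoms: N-bromosuccinimide, O=C1CCC(=O)N1Br
Why: Electrophilic aromatic bromination, expected at C3 (ortho to the free phenol) in preference to C5 (between two benzyloxy groups), as is usual for 2-hydroxy-4,6-dialkoxyaryl carbonyl compounds; this bromine later defines the 4→8 link.

Step 6
Reactants: 7 4,6-bis(benzyloxy)-3-bromo-2-hydroxybenzaldehyde
Product: 8 2-(allyloxy)-4,6-bis(benzyloxy)-3-bromobenzaldehyde (ring A of the middle unit)
Conditions: allyl bromide, K2CO3, DMF, 50 °C
Reagents that add atoms: allyl bromide, C=CCBr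
Why: Williamson allylation of the chelated phenol gives an ether that survives organolithium reagents, fluoride and carbonate and is removed selectively by palladium in step 15.

Step 7
Reactants: 6 2,4-bis(benzyloxy)-6-hydroxybenzaldehyde
Product: 9 2,4-bis(benzyloxy)-6-(tert-butyldimethylsilyloxy)benzaldehyde (ring A of the top unit)
Conditions: TBSCl, imidazole, DMF, rt
Reagents that add atoms: tert-butyldimethylsilyl chloride, C[Si](C)(Cl)C(C)(C)C
Why: Silylation of the phenol (silyl chloride–imidazole) gives an electrophilic aldehyde whose phenol can later be released by fluoride in the presence of allyl, benzyl and MOM ethers.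

Step 8
Reactants: 10 3,4-dihydroxyacetophenone
Product: 11 3,4-bis(pivaloyloxy)acetophenone
Conditions: PivCl (2.3 equiv), Et3N, DMAP (cat.), CH2Cl2, 0 °C → rt
Reagents that add atoms: pivaloyl chloride, CC(C)(C)C(Cl)=O
Why: DMAP-catalysed O-acylation installs hindered, electron-withdrawing esters, so that the B rings of the top and middle units will not stabilise a benzylic cation in step 18 and will resist carbonate, fluoride and hydride.

Step 9
Reactants: 11 3,4-bis(pivaloyloxy)acetophenone
Product: 12 2-bromo-1-[3,4-bis(pivaloyloxy)phenyl]ethanone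
Conditions: CuBr2 (2.1 equiv), EtOAc–CHCl3, reflux
Reagents that add atoms: copper dibromide, Br[Cu]Br
Why: α-Bromination of the aryl methyl ketone through its enol with CuBr2 (divalent copper is reduced to CuBr) stops at the monobromide and leaves the pivalates untouched.

Step 10
Reactants: 12 2-bromo-1-[3,4-bis(pivaloyloxy)phenyl]ethanone; 13 quinine or quinidine
Product: 14 N-{2-[3,4-bis(pivaloyloxy)phenyl]-2-oxoethyl}quininium or -quinidinium bromide
Conditions: THF, rt
Reagents that add atoms: none
Why: Menshutkin quaternisation at the quinuclidine nitrogen, the more nucleophilic of the two nitrogens, gives the ylide precursor with a chiral leaving group.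

Step 11
Reactants: 4 lower unit; 8 2-(allyloxy)-4,6-bis(benzyloxy)-3-bromobenzaldehyde
Product: 16 [2-(allyloxy)-4,6-bis(benzyloxy)-3-bromophenyl](lower-unit C6)methanol (epimer mixture at the carbinol carbon), via aryllithium 15 (not isolated)
Conditions: n-BuLi (1.05 equiv), THF, 0 °C; then 8 (1.1 equiv), −78 → −40 °C; aq NH4Cl
Reagents that add atoms: none
Why: Directed ortho-metalation at C6, the site flanked by both MOM ethers (to be confirmed by a D2O quench on a sample), followed by 1,2-addition of the aryllithium to the aldehyde fixes the C4(middle)–C6(lower) bond; the new carbinol center is formed without control and is erased at the quinone methide stage.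

Step 12
Reactants: 16 bromo carbinol; 9 2,4-bis(benzyloxy)-6-(tert-butyldimethylsilyloxy)benzaldehyde
Product: 18 bis-carbinol in which the former C–Br carbon carries CH(OH)[2,4-bis(benzyloxy)-6-(TBS-oxy)phenyl] (both carbinol carbons epimer mixtures), via dilithio species 17 (not isolated)
Conditions: t-BuLi (3.1 equiv), THF, −78 °C; then 9 (1.3 equiv), −78 → −40 °C; AcOH in THF at −78 °C
Reagents that add atoms: none
Why: Deprotonation of the hydroxyl, bromine–lithium exchange and 1,2-addition of the aryllithium to aldehyde 9 fix the C4(top)–C8(middle) bond at the carbon that carried bromine; the cold acidic quench prevents O-to-O silyl transfer, and the second carbinol center is again uncontrolled and transient.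

Step 13
Reactants: 18 bis-carbinol
Product: 19 bis(p-tolyl sulfone) (both hydroxyls of 18 replaced by p-toluenesulfonyl)
Conditions: p-TolSO2H (3 equiv), 4 Å molecular sieves, CH2Cl2, 0 °C → rt
Reagents that add atoms: p-toluenesulfinic acid, Cc1ccc(cc1)S(=O)O
Why: SN1 substitution, in which both carbinols (each flanked by two tri-oxygenated aryl rings) should ionise under the mild acid and be captured at sulfur by sulfinate, giving sulfones that leave only when the neighbouring phenol oxygen is set free.

Step 14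
Reactants: 19 bis(p-tolyl sulfone); 14 quininium or quinidinium bromide
Product: 21 top furan ketone: trans-(2S)-2-[3,4-bis(pivaloyloxy)benzoyl]-4,6-bis(benzyloxy)-2,3-dihydrobenzofuran-3-yl at C8 of the middle ring (lower sulfone and allyl ether retained), via top quinone methide 20 (not isolated)
Conditions: 14 (1.3 equiv, the pseudoenantiomer that gives the (2'S) furan), CsF (3 equiv), Cs2CO3 (3 equiv), CH2Cl2–MeCN, 0 °C → rt
Reagents that add atoms: none
Why: Fluoride removes the silyl group and the phenoxide expels sulfinate to give o-quinone methide 20, which undergoes the formal [4+1] annulation with the ammonium ylide from 14 (conjugate addition, then 5-exo-tet O-alkylation with loss of the alkaloid); trans at C2'/C3' follows from the reversible addition and the epimerisable ketone, the face of addition and hence (2'S) from the alkaloid leaving group, and the second sulfone stays because its flanking oxygen is allylated.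

Step 15
Reactants: 21 top furan ketone
Product: 22 phenol sulfone (allyl ether of 21 cleaved)
Conditions: Pd(PPh3)4 (5 mol %), p-TolSO2H (1.5 equiv), CH2Cl2, rt
Reagents that add atoms: none
Why: Tsuji–Trost deallylation through a π-allyl complex of zerovalent palladium with sulfinate as the allyl acceptor; the acidic medium keeps the phenol protonated so that the quinone methide is not released, and any ionisation of the sulfone is returned by the sulfinate present.

Step 16
Reactants: 22 phenol sulfone; 14 quininium or quinidinium bromide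
Product: 24 bis(furan ketone): middle ring closed to a second trans-(2S)-2-aroyl-2,3-dihydrobenzofuran whose C3' is bonded to C6 of the lower unit, via middle quinone methide 23 (not isolated)
Conditions: 14 (1.3 equiv, the pseudoenantiomer that gives the (2'S) furan), Cs2CO3 (3 equiv), CH2Cl2, rt
Reagents that add atoms: none
Why: Carbonate deprotonates the phenol, sulfinate is expelled and o-quinone methide 23 undergoes the same ammonium ylide [4+1] annulation as in step 14, trans by ring closure and (2'S) again from the alkaloid leaving group, which should override the weak bias of the remote stereocenters.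

Step 17
Reactants: 24 bis(furan ketone)
Product: 25 bis(furanyl carbinol): both ketones reduced to (S) carbinols, furans (2'S)-trans
Conditions: LiBH(s-Bu)3 (L-Selectride, 2.6 equiv), THF, −78 °C; aq NH4Cl
Reagents that add atoms: none
Why: Felkin–Anh addition of a bulky, non-chelating hydride: with O1' anti to the incoming hydride and the hydride passing the C2' hydrogen, each ketone should give the (S) carbinol (syn to O1'), whereas a chelating reductant would give the epimers, which the double inversion of step 18 would turn into the 2,3-trans series.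

Step 18
Reactants: 25 bis(furanyl carbinol)
Product: 28 protected trimer with 3-acetates in the top and middle units (2,3-cis-3,4-trans; lower unit 5,7-di-O-MOM), via bis(chloromethanesulfonate) 26 (not isolated), via bis(oxonium) ion 27 (not isolated)
Conditions: ClCH2SO2Cl (3 equiv), 2,6-lutidine, CH2Cl2, −20 → 0 °C; then Zn(OAc)2 (8 equiv), AcOH–1,4-dioxane (1:1), rt → 50 °C
Reagents that add atoms: zinc acetate, CC(=O)[O-].CC(=O)[O-].[Zn+2]
Why: Proposed new method: each carbinol is converted into a chloromethanesulfonate, and on warming with zinc acetate the furan oxygen O1', which can stand anti-periplanar to the C–O sulfonate bond, displaces the sulfonate with inversion at the benzylic carbon to give an aryl-bridged oxonium ion, which acetate opens at C2' with inversion, so that the furan carbon becomes C3 (acetoxy) and the former carbinol carbon becomes C2 bonded to O1. The closest known reaction type is the zinc acetate-promoted, stereospecific ring expansion of 2-(1-sulfonyloxyalkyl)tetrahydrofurans to 3-acetoxytetrahydropyrans through bicyclic oxonium ions, which has not been shown for benzylic carbinols on dihydrobenzofuran (aryl ether) oxygens or as a double event. Each ring C is closed in two stages: the O1–C2 bond forms in a 3-exo-tet displacement, and the six-membered ring then results from the endo-mode SN2 opening of the oxonium ion at the ring carbon, which enlarges the five-membered ring by one atom. C2 of each unit is controlled by the carbinol configuration (S, from step 17) through inversion, C3 by the furan C2' configuration (S, from the annulations) through inversion, and C4 is carried over from the trans furan, so that a syn carbinol on a trans furan gives 2,3-cis-3,4-trans. The step needs displacement by O1' in place of ionisation or direct substitution, and acetate capture at C3 in place of the benzylic carbon: the pivalate-bearing, electron-poor B rings disfavour a free benzylic cation and shift the opening away from the benzylic carbon, the chroman-3-yl acetate once formed is inert, and a benzylic sulfonate re-formed by internal return re-enters the oxonium ion. Acetate is used in large excess in acetic acid so that it outruns the ortho ether oxygens of the neighbouring aryl groups and a 1,2-hydride shift from C4.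

Step 19
Reactants: 28 protected trimer diacetate
Product: 29 trimer with free 3-hydroxyls and free B-ring catechols in the top and middle units (lower unit and A rings still protected)
Conditions: K2CO3 (8 equiv), degassed MeOH–THF, 0 °C → rt, argon; Amberlite IR-120 (H+)
Reagents that add atoms: none
Why: Base-catalysed transesterification (methanolysis) removes the two secondary acetates and the four aryl pivalates in one operation without touching a stereocenter; oxygen is excluded because the catecholates formed are easily oxidised.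

Step 20
Reactants: 29 deacylated trimer
Product: 30 trimer with free 5,7-hydroxyls in the lower unit
Conditions: HCl (1.25 M in MeOH, 6 equiv), THF–MeOH, 0 °C → rt
Reagents that add atoms: none
Why: Acid-catalysed acetal cleavage of the two aryl MOM ethers under conditions mild enough to leave the interflavan bonds, the benzyl ethers and the diphenylmethylene ketal intact.

Step 21
Reactants: 30 partly deprotected trimer
Product: 31 epicatechin-(4β→8)-epicatechin-(4β→6)-epicatechin (CNP0178679.3)
Conditions: H2 (1 atm), Pd(OH)2/C, THF–MeOH–H2O, rt; filtration, lyophilisation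
Reagents that add atoms: none
Why: Hydrogenolysis of the five benzyl ethers and of the benzylic C–O bonds of the diphenylmethylene ketal over Pd(OH)2 on carbon, conditions under which the ring C benzylic ether bonds of flavan-3-ols are normally retained, should release the free trimer.

## Compound list

1 | (−)-epicatechin | Oc1cc(O)c2c(c1)O[C@H](c1ccc(O)c(O)c1)[C@H](O)C2 | starting material
2 | 3',4'-O-(diphenylmethylene)-(−)-epicatechin | Oc1cc(O)c2c(c1)O[C@H](c1ccc3OC(c4ccccc4)(c4ccccc4)Oc3c1)[C@H](O)C2 | intermediate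
3 | 5,7-bis-O-(methoxymethyl)-3',4'-O-(diphenylmethylene)-(−)-epicatechin | COCOc1cc(OCOC)c2c(c1)O[C@H](c1ccc3OC(c4ccccc4)(c4ccccc4)Oc3c1)[C@H](O)C2 | intermediate
4 | 3-O-benzyl-5,7-bis-O-(methoxymethyl)-3',4'-O-(diphenylmethylene)-(−)-epicatechin | COCOc1cc(OCOC)c2c(c1)O[C@H](c1ccc3OC(c4ccccc4)(c4ccccc4)Oc3c1)[C@H](OCc1ccccc1)C2 | intermediate
5 | 2,4,6-trihydroxybenzaldehyde | O=Cc1c(O)cc(O)cc1O | starting material
6 | 2,4-bis(benzyloxy)-6-hydroxybenzaldehyde | O=Cc1c(O)cc(OCc2ccccc2)cc1OCc1ccccc1 | intermediate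
7 | 4,6-bis(benzyloxy)-3-bromo-2-hydroxybenzaldehyde | O=Cc1c(O)c(Br)c(OCc2ccccc2)cc1OCc1ccccc1 | intermediate
8 | 2-(allyloxy)-4,6-bis(benzyloxy)-3-bromobenzaldehyde | O=Cc1c(OCC=C)c(Br)c(OCc2ccccc2)cc1OCc1ccccc1 | intermediate
9 | 2,4-bis(benzyloxy)-6-(tert-butyldimethylsilyloxy)benzaldehyde | O=Cc1c(O[Si](C)(C)C(C)(C)C)cc(OCc2ccccc2)cc1OCc1ccccc1 | intermediate
10 | 3,4-dihydroxyacetophenone | CC(=O)c1ccc(O)c(O)c1 | starting material
11 | 3,4-bis(pivaloyloxy)acetophenone | CC(=O)c1ccc(OC(=O)C(C)(C)C)c(OC(=O)C(C)(C)C)c1 | intermediate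
12 | 2-bromo-1-[3,4-bis(pivaloyloxy)phenyl]ethanone | BrCC(=O)c1ccc(OC(=O)C(C)(C)C)c(OC(=O)C(C)(C)C)c1 | intermediate
13 | quinine or quinidine (one alkaloid, written without stereodescriptors here and in 14) | COc1ccc2nccc(C(C3CC4CCN3CC4C=C)O)c2c1 | starting material
14 | N-{2-[3,4-bis(pivaloyloxy)phenyl]-2-oxoethyl}quininium or -quinidinium bromide | COc1ccc2nccc(C(C3CC4CC[N+]3(CC(=O)c5ccc(OC(=O)C(C)(C)C)c(OC(=O)C(C)(C)C)c5)CC4C=C)O)c2c1.[Br-] | intermediate
15 | C6-lithio derivative of 4 | [Li]c1c(OCOC)cc2c(c1OCOC)C[C@@H](OCc9ccccc9)[C@@H](c3ccc4OC(c5ccccc5)(c5ccccc5)Oc4c3)O2 | intermediate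
16 | bromo carbinol linking C6 of the lower unit to ring A of the middle unit (carbinol epimers) | C=CCOc1c(Br)c(OCc9ccccc9)cc(OCc9ccccc9)c1C(O)c3c(OCOC)cc4c(c3OCOC)C[C@@H](OCc9ccccc9)[C@@H](c5ccc6OC(c7ccccc7)(c7ccccc7)Oc6c5)O4 | intermediate
17 | O,C-dilithio derivative of 16 (lithium alkoxide, aryllithium at the former C–Br) | C=CCOc1c([Li])c(OCc9ccccc9)cc(OCc9ccccc9)c1C(O[Li])c3c(OCOC)cc4c(c3OCOC)C[C@@H](OCc9ccccc9)[C@@H](c5ccc6OC(c7ccccc7)(c7ccccc7)Oc6c5)O4 | intermediate
18 | bis-carbinol (top ring A O-TBS, middle ring A O-allyl; both carbinol carbons epimer mixtures) | c9ccccc9COc1cc(OCc9ccccc9)c(C(O)c2c(OCc9ccccc9)cc(OCc9ccccc9)c(C(O)c3c(OCOC)cc4c(c3OCOC)C[C@@H](OCc9ccccc9)[C@@H](c5ccc6OC(c7ccccc7)(c7ccccc7)Oc6c5)O4)c2OCC=C)c(O[Si](C)(C)C(C)(C)C)c1 | intermediate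
19 | bis(p-tolyl sulfone) of 18 | c9ccccc9COc1cc(OCc9ccccc9)c(C(c2c(OCc9ccccc9)cc(OCc9ccccc9)c(C(c3c(OCOC)cc4c(c3OCOC)C[C@@H](OCc9ccccc9)[C@@H](c5ccc6OC(c7ccccc7)(c7ccccc7)Oc6c5)O4)S(=O)(=O)c8ccc(C)cc8)c2OCC=C)S(=O)(=O)c8ccc(C)cc8)c(O[Si](C)(C)C(C)(C)C)c1 | intermediate
20 | top o-quinone methide (exocyclic carbon on C8 of the middle ring; lower sulfone and allyl ether retained) | O=C1C=C(OCc9ccccc9)C=C(OCc9ccccc9)C1=Cc2c(OCc9ccccc9)cc(OCc9ccccc9)c(C(c3c(OCOC)cc4c(c3OCOC)C[C@@H](OCc9ccccc9)[C@@H](c5ccc6OC(c7ccccc7)(c7ccccc7)Oc6c5)O4)S(=O)(=O)c8ccc(C)cc8)c2OCC=C | intermediate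
21 | top trans-(2S)-2-aroyl-3-aryl-2,3-dihydrobenzofuran with lower sulfone and allyl ether | c9ccccc9COc1cc(OCc9ccccc9)c2c(c1)O[C@H](C(=O)c3ccc(OC(=O)C(C)(C)C)c(OC(=O)C(C)(C)C)c3)[C@H]2c1c(OCc9ccccc9)cc(OCc9ccccc9)c(C(c3c(OCOC)cc4c(c3OCOC)C[C@@H](OCc9ccccc9)[C@@H](c5ccc6OC(c7ccccc7)(c7ccccc7)Oc6c5)O4)S(=O)(=O)c8ccc(C)cc8)c1OCC=C | intermediate
22 | phenol sulfone (21 without allyl) | c9ccccc9COc1cc(OCc9ccccc9)c2c(c1)O[C@H](C(=O)c3ccc(OC(=O)C(C)(C)C)c(OC(=O)C(C)(C)C)c3)[C@H]2c1c(OCc9ccccc9)cc(OCc9ccccc9)c(C(c3c(OCOC)cc4c(c3OCOC)C[C@@H](OCc9ccccc9)[C@@H](c5ccc6OC(c7ccccc7)(c7ccccc7)Oc6c5)O4)S(=O)(=O)c8ccc(C)cc8)c1O | intermediate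
23 | middle o-quinone methide (exocyclic carbon on C6 of the lower unit; top furan ketone on C8) | c9ccccc9COc1cc(OCc9ccccc9)c2c(c1)O[C@H](C(=O)c3ccc(OC(=O)C(C)(C)C)c(OC(=O)C(C)(C)C)c3)[C@H]2C1=C(OCc9ccccc9)C=C(OCc9ccccc9)C(=Cc3c(OCOC)cc4c(c3OCOC)C[C@@H](OCc9ccccc9)[C@@H](c5ccc6OC(c7ccccc7)(c7ccccc7)Oc6c5)O4)C1=O | intermediate
24 | bis(trans-(2S)-2-aroyl-3-aryl-2,3-dihydrobenzofuran) joined to C6 of the lower unit | c9ccccc9COc1cc(OCc9ccccc9)c2c(c1)O[C@H](C(=O)c3ccc(OC(=O)C(C)(C)C)c(OC(=O)C(C)(C)C)c3)[C@H]2c1c(OCc9ccccc9)cc(OCc9ccccc9)c2c1O[C@H](C(=O)c3ccc(OC(=O)C(C)(C)C)c(OC(=O)C(C)(C)C)c3)[C@H]2c1c(OCOC)cc2c(c1OCOC)C[C@@H](OCc9ccccc9)[C@@H](c3ccc4OC(c5ccccc5)(c5ccccc5)Oc4c3)O2 | intermediate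
25 | bis(trans-3-aryl-2,3-dihydrobenzofuran-2-yl) aryl carbinol, both carbinols (S), both furans (2'S)-trans (key-step precursor) | c9ccccc9COc1cc(OCc9ccccc9)c2c(c1)O[C@H]([C@@H](O)c3ccc(OC(=O)C(C)(C)C)c(OC(=O)C(C)(C)C)c3)[C@H]2c1c(OCc9ccccc9)cc(OCc9ccccc9)c2c1O[C@H]([C@@H](O)c3ccc(OC(=O)C(C)(C)C)c(OC(=O)C(C)(C)C)c3)[C@H]2c1c(OCOC)cc2c(c1OCOC)C[C@@H](OCc9ccccc9)[C@@H](c3ccc4OC(c5ccccc5)(c5ccccc5)Oc4c3)O2 | intermediate
26 | bis(chloromethanesulfonate) of 25 | c9ccccc9COc1cc(OCc9ccccc9)c2c(c1)O[C@H]([C@@H](OS(=O)(=O)CCl)c3ccc(OC(=O)C(C)(C)C)c(OC(=O)C(C)(C)C)c3)[C@H]2c1c(OCc9ccccc9)cc(OCc9ccccc9)c2c1O[C@H]([C@@H](OS(=O)(=O)CCl)c3ccc(OC(=O)C(C)(C)C)c(OC(=O)C(C)(C)C)c3)[C@H]2c1c(OCOC)cc2c(c1OCOC)C[C@@H](OCc9ccccc9)[C@@H](c3ccc4OC(c5ccccc5)(c5ccccc5)Oc4c3)O2 | intermediate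
27 | bis(aryl-bridged oxonium) ion, bis(chloromethanesulfonate) salt (formal; the two units are expected to react one after the other) | c9ccccc9COc1cc(OCc9ccccc9)c2c(c1)[O+]6[C@H]([C@H]6c3ccc(OC(=O)C(C)(C)C)c(OC(=O)C(C)(C)C)c3)[C@H]2c1c(OCc9ccccc9)cc(OCc9ccccc9)c2c1[O+]6[C@H]([C@H]6c3ccc(OC(=O)C(C)(C)C)c(OC(=O)C(C)(C)C)c3)[C@H]2c1c(OCOC)cc2c(c1OCOC)C[C@@H](OCc9ccccc9)[C@@H](c3ccc4OC(c5ccccc5)(c5ccccc5)Oc4c3)O2.[O-]S(=O)(=O)CCl.[O-]S(=O)(=O)CCl | intermediate
28 | protected trimer, 3-acetates in the top and middle units (2R,3R, 4β), lower unit 5,7-di-O-MOM (key-step product) | c9ccccc9COc1cc(OCc9ccccc9)c2c(c1)O[C@H](c3ccc(OC(=O)C(C)(C)C)c(OC(=O)C(C)(C)C)c3)[C@H](OC(C)=O)[C@H]2c1c(OCc9ccccc9)cc(OCc9ccccc9)c2c1O[C@H](c3ccc(OC(=O)C(C)(C)C)c(OC(=O)C(C)(C)C)c3)[C@H](OC(C)=O)[C@H]2c1c(OCOC)cc2c(c1OCOC)C[C@@H](OCc9ccccc9)[C@@H](c3ccc4OC(c5ccccc5)(c5ccccc5)Oc4c3)O2 | intermediate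
29 | deacylated trimer (free 3-OH and B-ring catechols in the top and middle units) | c9ccccc9COc1cc(OCc9ccccc9)c2c(c1)O[C@H](c3ccc(O)c(O)c3)[C@H](O)[C@H]2c1c(OCc9ccccc9)cc(OCc9ccccc9)c2c1O[C@H](c3ccc(O)c(O)c3)[C@H](O)[C@H]2c1c(OCOC)cc2c(c1OCOC)C[C@@H](OCc9ccccc9)[C@@H](c3ccc4OC(c5ccccc5)(c5ccccc5)Oc4c3)O2 | intermediate
30 | trimer after MOM removal (benzyl ethers and ketal left) | c9ccccc9COc1cc(OCc9ccccc9)c2c(c1)O[C@H](c3ccc(O)c(O)c3)[C@H](O)[C@H]2c1c(OCc9ccccc9)cc(OCc9ccccc9)c2c1O[C@H](c3ccc(O)c(O)c3)[C@H](O)[C@H]2c1c(O)cc2c(c1O)C[C@@H](OCc9ccccc9)[C@@H](c3ccc4OC(c5ccccc5)(c5ccccc5)Oc4c3)O2 | intermediate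
31 | epicatechin-(4β→8)-epicatechin-(4β→6)-epicatechin (CNP0178679.3) | Oc1cc(O)c2c(c1)O[C@H](c1ccc(O)c(O)c1)[C@H](O)[C@H]2c1c(O)cc(O)c2c1O[C@H](c1ccc(O)c(O)c1)[C@H](O)[C@H]2c1c(O)cc2c(c1O)C[C@@H](O)[C@@H](c1ccc(O)c(O)c1)O2 | target

## Step count and risks

Total step count: 21. Longest linear sequence: 14 steps (steps 1–3 and 11–21).

**Step 18 (Proposed new method).** What may go wrong:
- acetate opening of the oxonium ion at the benzylic carbon, which returns an unexpanded furan acetate with net retention;
- attack of an ortho ether oxygen of the neighbouring aryl group at C3 (5-exo) with loss of a benzyl or MOM group;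
- a 1,2-hydride shift from C4 toward the opening C3–O bond;
- ionisation at the benzylic carbon with loss of the C2 configuration;
- partial acetolysis of the MOM ethers.

Fallback, known chemistry only, setting out from 1 and coming back at 31: the upper rings C are not built but taken from epicatechin, and the interflavan bonds are made by C4-cation coupling. Compound 1 is benzylated at its four phenols (BnBr, K2CO3, DMF) to 5,7,3',4'-tetra-O-benzyl-(−)-epicatechin F1. Oxidation of F1 at C4 with DDQ in the presence of 2-ethoxyethanol gives the 4β-(2-ethoxyethoxy) ether F2 as the electrophile. Bromination of F1 with NBS at C8 gives 8-bromo-5,7,3',4'-tetra-O-benzyl-(−)-epicatechin F3. TMSOTf-promoted Friedel–Crafts coupling of F2 with excess F3 (C8 blocked, attack through C6, trans to the 3-hydroxyl) gives the 4β→6 dimer F4. A second TMSOTf coupling of F2 with F4 at the free C8 of its upper unit gives the protected 4β→8, 4β→6 trimer F5. Hydrogenolysis (H2, Pd(OH)2/C, Et3N, THF–MeOH–H2O) removes the twelve benzyl groups and the bromine and gives 31.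

**Step 14.** What may go wrong: slow addition of the bulky alkaloid-bound ylide to the crowded, donor-stabilised quinone methide, so that sulfinate return or oligomerisation of the quinone methide competes, and poor facial selectivity in the addition.

Fallback, setting out from 16 and coming back at 21: anionic generation of the quinone methide, a small achiral ylide and separation in place of auxiliary control. Compound 16 is converted into 17 as in step 12 and added to 2,4-bis(benzyloxy)-6-(tert-butoxycarbonyloxy)benzaldehyde F6 (from 6, Boc2O, DMAP). The new alkoxide takes over the Boc group from the neighbouring phenol oxygen, and MgBr2·OEt2 then expels tert-butyl carbonate to release the top o-quinone methide with free lower carbinol F9, under conditions in which the lower carbinol is an inert alkoxide. F9 is trapped by pre-formed dimethylsulfonium 2-[3,4-bis(pivaloyloxy)phenyl]-2-oxoethylide F8, made from 12 and Me2S through the sulfonium bromide F7 and then K2CO3. This [4+1] annulation is trans-selective but not face-selective. The two trans diastereomers are separated by chromatography, and the (2'S)-trans furan carbinol F10 is treated with p-TolSO2H as in step 13 to give 21.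

**Step 16.** What may go wrong: the same loss of rate and facial selectivity as in step 14, made worse because the ring-closing phenoxide oxygen lies next to the bulky top furan.

Fallback, setting out from 22 and coming back at 24: acid catalysis and catalyst control in place of base and auxiliary control. Compound 22 in CHCl3 with a chiral 3,3'-bis(2,4,6-triisopropylphenyl)-1,1'-binaphthyl-2,2'-diyl hydrogen phosphate (10 mol %, enantiomer chosen on a model quinone methide) loses p-toluenesulfinic acid to give the acid-bound quinone methide 23. This takes up 2-diazo-1-[3,4-bis(pivaloyloxy)phenyl]ethanone F11 (from 11 by detrifluoroacetylative diazo transfer: LiN(SiMe3)2, CF3CO2CH2CF3, then MsN3, Et3N) with loss of nitrogen, in the known cis-selective [4+1] annulation of o-quinone methides with diazoketones. The resulting 2',3'-cis ketone F12 is epimerised at C2' with DBU to the trans ketone 24.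

## Further compounds

F1 | step 18 | 5,7,3',4'-tetra-O-benzyl-(−)-epicatechin | c9ccccc9COc1cc(OCc9ccccc9)c2c(c1)O[C@H](c1ccc(OCc9ccccc9)c(OCc9ccccc9)c1)[C@H](O)C2
F2 | step 18 | 4β-(2-ethoxyethoxy)-5,7,3',4'-tetra-O-benzyl-(−)-epicatechin | c9ccccc9COc1cc(OCc9ccccc9)c2c(c1)O[C@H](c1ccc(OCc9ccccc9)c(OCc9ccccc9)c1)[C@H](O)[C@H]2OCCOCC
F3 | step 18 | 8-bromo-5,7,3',4'-tetra-O-benzyl-(−)-epicatechin | c9ccccc9COc1cc(OCc9ccccc9)c2c(c1Br)O[C@H](c1ccc(OCc9ccccc9)c(OCc9ccccc9)c1)[C@H](O)C2
F4 | step 18 | octa-O-benzyl epicatechin-(4β→6)-(8-bromoepicatechin) | c9ccccc9COc1cc(OCc9ccccc9)c2c(c1)O[C@H](c1ccc(OCc9ccccc9)c(OCc9ccccc9)c1)[C@H](O)[C@H]2c1c(OCc9ccccc9)c(Br)c2c(c1OCc9ccccc9)C[C@@H](O)[C@@H](c1ccc(OCc9ccccc9)c(OCc9ccccc9)c1)O2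
F5 | step 18 | dodeca-O-benzyl epicatechin-(4β→8)-epicatechin-(4β→6)-(8-bromoepicatechin) | c9ccccc9COc1cc(OCc9ccccc9)c2c(c1)O[C@H](c1ccc(OCc9ccccc9)c(OCc9ccccc9)c1)[C@H](O)[C@H]2c1c(OCc9ccccc9)cc(OCc9ccccc9)c2c1O[C@H](c1ccc(OCc9ccccc9)c(OCc9ccccc9)c1)[C@H](O)[C@H]2c1c(OCc9ccccc9)c(Br)c2c(c1OCc9ccccc9)C[C@@H](O)[C@@H](c1ccc(OCc9ccccc9)c(OCc9ccccc9)c1)O2
F6 | step 14 | 2,4-bis(benzyloxy)-6-(tert-butoxycarbonyloxy)benzaldehyde | O=Cc1c(OC(=O)OC(C)(C)C)cc(OCc2ccccc2)cc1OCc1ccccc1
F7 | step 14 | dimethyl{2-[3,4-bis(pivaloyloxy)phenyl]-2-oxoethyl}sulfonium bromide | C[S+](C)CC(=O)c1ccc(OC(=O)C(C)(C)C)c(OC(=O)C(C)(C)C)c1.[Br-]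
F8 | step 14 | dimethylsulfonium 2-[3,4-bis(pivaloyloxy)phenyl]-2-oxoethylide | C[S+](C)[CH-]C(=O)c1ccc(OC(=O)C(C)(C)C)c(OC(=O)C(C)(C)C)c1
F9 | step 14 | top o-quinone methide with free lower carbinol | O=C1C=C(OCc9ccccc9)C=C(OCc9ccccc9)C1=Cc2c(OCc9ccccc9)cc(OCc9ccccc9)c(C(O)c3c(OCOC)cc4c(c3OCOC)C[C@@H](OCc9ccccc9)[C@@H](c5ccc6OC(c7ccccc7)(c7ccccc7)Oc6c5)O4)c2OCC=C
F10 | step 14 | (2'S)-trans furan carbinol (21 with hydroxyl in place of the sulfonyl group) | c9ccccc9COc1cc(OCc9ccccc9)c2c(c1)O[C@H](C(=O)c3ccc(OC(=O)C(C)(C)C)c(OC(=O)C(C)(C)C)c3)[C@H]2c1c(OCc9ccccc9)cc(OCc9ccccc9)c(C(O)c3c(OCOC)cc4c(c3OCOC)C[C@@H](OCc9ccccc9)[C@@H](c5ccc6OC(c7ccccc7)(c7ccccc7)Oc6c5)O4)c1OCC=C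
F11 | step 16 | 2-diazo-1-[3,4-bis(pivaloyloxy)phenyl]ethanone | [N-]=[N+]=CC(=O)c1ccc(OC(=O)C(C)(C)C)c(OC(=O)C(C)(C)C)c1
F12 | step 16 | bis(furan ketone) with 2',3'-cis middle furan (C2' epimer of 24) | c9ccccc9COc1cc(OCc9ccccc9)c2c(c1)O[C@H](C(=O)c3ccc(OC(=O)C(C)(C)C)c(OC(=O)C(C)(C)C)c3)[C@H]2c1c(OCc9ccccc9)cc(OCc9ccccc9)c2c1O[C@@H](C(=O)c3ccc(OC(=O)C(C)(C)C)c(OC(=O)C(C)(C)C)c3)[C@H]2c1c(OCOC)cc2c(c1OCOC)C[C@@H](OCc9ccccc9)[C@@H](c3ccc4OC(c5ccccc5)(c5ccccc5)Oc4c3)O2
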